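**Retrosynthetic overview**

1. Feature: the ten-membered carbocycle C1–C10 holds the diene C2=C3–C4=C5 with C2=C3 trans and C4=C5 cis inside the ring, and C3 is tied back to C10 by the oxygen of the five-membered furanone ring (O, C3, C2, C1, C10). This is the cis,trans-diene that conrotatory opening of a cyclobutene cis-fused to an eight-membered ring delivers.
2. Key disconnection: C2–C3 and C4–C5 are made by [2+2] cycloaddition of the C2=C5 enone of a cyclooctenone with the C3≡C4 alkyne hung on the C10 oxygen; the C2–C5 bond of the cyclobutene is then broken by 4π electrocyclic opening (eight- to ten-membered ring). After it: lactone carbonyl restored at C12, α-methylenation (C13), silyl removal.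
3. Repair: the alkynyl ether needs n-BuLi (trichloroethylene method), which no ketone, lactone or ester survives, and it would divert a metathesis catalyst into enyne metathesis. So the eight-membered ring is closed first (C2=C5, ring-closing metathesis) on a dichlorovinyl ether, the alkyne is unveiled on a carbonyl-free ring, and only then are the C1 ketone and the C8 isobutyrate put in; the lactone carbonyl rides through the key step as its O-methyl lactol (C12).
4. C6, C7, C8: diisopinocampheylboron syn aldol of a C8 ketone with acrolein (C6–C7 bond), then hydroxyl-directed anti reduction at C8. C10 comes from (R)-citramalic acid, whose dioxolanone is opened by the new C8 hydroxyl to a temporary C1/C8 lactone.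
5. Order of rings: tetrahydrofuran (lactone surrogate) → cyclooctene → furanone and cyclobutene (key step) → ten-membered ring by expansion; the lactone is regenerated from the tetrahydrofuran at the end.

Key step: step 14

Remark: locants are germacrane numbers (C1 ketone, C2 and C3 furanone carbons, C4 bears C15, C5 alkene CH, C6 lactone O–CH, C7 bears C11, C8 acyloxy CH, C9 CH2, C10 quaternary with methyl C14, C12 lactone carbonyl, C13 methylene).
Remark: intermediates between the acetal formation and the lactol oxidation are anomer mixtures at C12, and those between the vinyl addition and the allylic oxidation are epimer mixtures at C1; both centres are removed later and are left open in the SMILES.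
Assumption: the (−)-boron reagent of step 3 is taken to add to the si face of acrolein, the sense it shows in allylborations with the same ligands; the configuration of the aldol would be checked (Mosher esters) and the (+)-reagent used if the sense were opposite.

**Route**

Step 1
Reactants: 1 (R)-citramalic acid
Product: 2 (R)-2-(2,2,4-trimethyl-5-oxo-1,3-dioxolan-4-yl)acetic acid
Conditions: Me2C(OMe)2, TsOH (cat.), 23 °C
Reagents that add atoms: 2,2-dimethoxypropane, COC(C)(C)OC
Why: Acid-catalysed acetalisation of the α-hydroxy acid (1,3-dioxolan-4-one formation) ties the tertiary C10 hydroxyl and the C1 carboxyl into a five-membered ring and leaves the C8 carboxyl free, with no bond to the stereocentre touched.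

Step 2
Reactants: 2 (R)-2-(2,2,4-trimethyl-5-oxo-1,3-dioxolan-4-yl)acetic acid; 3 [2-(1,3-dioxolan-2-yl)ethyl]magnesium bromide
Product: 5 (R)-5-[4-(1,3-dioxolan-2-yl)-2-oxobutyl]-2,2,5-trimethyl-1,3-dioxolan-4-one, via acid chloride 4 (not isolated)
Conditions: (COCl)2, DMF (cat.), CH2Cl2, 0→23 °C, evaporate; then 3, Fe(acac)3 (3 mol %), THF, −78 °C
Reagents that add atoms: none
Why: Acid chloride formation and iron-catalysed Grignard acylation (ketone synthesis) are fast at −78 °C and should stop at the C8 ketone without attack on the dioxolanone carbonyl.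

Step 3
Reactants: 5 (R)-5-[4-(1,3-dioxolan-2-yl)-2-oxobutyl]-2,2,5-trimethyl-1,3-dioxolan-4-one; 6 acrolein
Product: 8 (R)-5-[(3S,4R)-3-(1,3-dioxolan-2-ylmethyl)-4-hydroxy-2-oxohex-5-en-1-yl]-2,2,5-trimethyl-1,3-dioxolan-4-one, via Z boron enolate 7 (not isolated)
Conditions: (−)-Ipc2BOTf, i-Pr2NEt, CH2Cl2, −78 °C; 6, −78→−20 °C; H2O2, MeOH, pH 7 buffer, 0 °C
Reagents that add atoms: none
Why: Boron-mediated syn aldol reaction: the bulky boron triflate should enolise the less hindered C7 methylene (not C9, where a β-oxygen would be lost) to the Z enolate, whose chair transition state gives the 6,7-syn adduct, while the isopinocampheyl ligands direct attack to the si face of acrolein and so set C6 (reagent control; the minor diastereomer is removed by chromatography).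

Step 4
Reactants: 8 (R)-5-[(3S,4R)-3-(1,3-dioxolan-2-ylmethyl)-4-hydroxy-2-oxohex-5-en-1-yl]-2,2,5-trimethyl-1,3-dioxolan-4-one
Product: 10 (3R,5R)-5-[(2S,3R)-1-(1,3-dioxolan-2-yl)-3-hydroxypent-4-en-2-yl]-3-hydroxy-3-methyldihydrofuran-2(3H)-one, via anti-1,3-diol 9 (not isolated)
Conditions: Me4NBH(OAc)3, MeCN/AcOH, −30 °C; work-up; then DBU (cat.), CH2Cl2, 23 °C
Reagents that add atoms: none
Why: Hydroxyl-directed 1,3-anti reduction (Evans–Saksena): the C6 alkoxyborohydride delivers hydride through a chair and sets the C8 carbinol anti to C6–OH, and the new C8 hydroxyl then opens the dioxolanone by 5-exo transesterification with loss of acetone, which frees the C10 hydroxyl and masks C8–O and C1 as a γ-lactone (the C6 hydroxyl would need a seven-membered ring).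

Step 5
Reactants: 10 (3R,5R)-5-[(2S,3R)-1-(1,3-dioxolan-2-yl)-3-hydroxypent-4-en-2-yl]-3-hydroxy-3-methyldihydrofuran-2(3H)-one
Product: 11 (3R,5R)-3-hydroxy-5-[(2R,3R)-5-methoxy-2-vinyltetrahydrofuran-3-yl]-3-methyldihydrofuran-2(3H)-one
Conditions: MeOH, TsOH·H2O (cat.), 23 °C
Reagents that add atoms: methanol, CO
Why: Acid-catalysed transacetalisation: the only free secondary hydroxyl (C6) closes onto the C12 acetal carbon to the five-membered O-methyl lactol (the masked lactone, trans at C6/C7 as fixed by the aldol), which leaves the tertiary C10 hydroxyl as the only free OH.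

Step 6
Reactants: 11 (3R,5R)-3-hydroxy-5-[(2R,3R)-5-methoxy-2-vinyltetrahydrofuran-3-yl]-3-methyldihydrofuran-2(3H)-one; 12 trichloroethylene
Product: 13 (3R,5R)-3-[(E)-1,2-dichlorovinyloxy]-5-[(2R,3R)-5-methoxy-2-vinyltetrahydrofuran-3-yl]-3-methyldihydrofuran-2(3H)-one
Conditions: KH, THF, 0→23 °C
Reagents that add atoms: none
Why: Addition of the potassium alkoxide to dichloroacetylene formed in situ from trichloroethylene (first half of the trichloroethylene route to alkynyl ethers) should give the robust (E)-1,2-dichlorovinyl ether of the tertiary alcohol; the lactone has no enolisable α-hydrogen.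

Step 7
Reactants: 13 (3R,5R)-3-[(E)-1,2-dichlorovinyloxy]-5-[(2R,3R)-5-methoxy-2-vinyltetrahydrofuran-3-yl]-3-methyldihydrofuran-2(3H)-one
Product: 14 (3R,5R)-3-[(E)-1,2-dichlorovinyloxy]-5-[(2R,3R)-5-methoxy-2-vinyltetrahydrofuran-3-yl]-3-methyltetrahydrofuran-2-ol
Conditions: i-Bu2AlH, CH2Cl2, −78 °C
Reagents that add atoms: none
Why: Partial reduction of a lactone to the lactol at −78 °C; the dichlorovinyl ether and the acetal are inert to the hydride.

Step 8
Reactants: 14 (3R,5R)-3-[(E)-1,2-dichlorovinyloxy]-5-[(2R,3R)-5-methoxy-2-vinyltetrahydrofuran-3-yl]-3-methyltetrahydrofuran-2-ol; 15 vinylmagnesium bromide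
Product: 16 (1R,3R)-3-[(E)-1,2-dichlorovinyloxy]-1-[(2R,3R)-5-methoxy-2-vinyltetrahydrofuran-3-yl]-3-methylhex-5-ene-1,4-diol
Conditions: 15 (4 equiv), THF, 0→23 °C
Reagents that add atoms: none
Why: Grignard addition to the open hydroxy-aldehyde form of the lactol gives the C1 allylic alcohol and frees C8–OH; both C1 epimers are carried on because C1 becomes the ketone in step 12.

Step 9
Reactants: 16 (1R,3R)-3-[(E)-1,2-dichlorovinyloxy]-1-[(2R,3R)-5-methoxy-2-vinyltetrahydrofuran-3-yl]-3-methylhex-5-ene-1,4-diol
Product: 17 cis-cyclooctene diol: ring C1(OH)–C2=C5–C6–C7–C8(OH)–C9H2–C10(CH3)[O–(E)-CCl=CHCl], trans-fused at C6–C7 to a tetrahydrofuran (O on C6; C11H2 on C7; C12 bears OCH3); 6R,7R,8R,10R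
Conditions: second-generation Grubbs catalyst (10 mol %), 1,4-benzoquinone (10 mol %), CH2Cl2 (2 mM), 40 °C
Reagents that add atoms: none
Why: Ring-closing olefin metathesis of the two monosubstituted alkenes, helped by the trans-fused tetrahydrofuran and the quaternary C10, should close the cis-cyclooctene at C2=C5; the trisubstituted dichlorovinyl ether cannot enter the cycle, whereas the later alkynyl ether would undergo enyne metathesis, which is why the ring is closed at this stage.

Step 10
Reactants: 17 cis-cyclooctene diol with C10 dichlorovinyl ether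
Product: 19 cis-cyclooctene triol: as 17 but with C10–O–C≡C–CH2OH (C3≡C4–C15), via trilithio alkoxyacetylide 18 (not isolated)
Conditions: n-BuLi (5 equiv), THF, −78→−40 °C; CH2O (monomer from cracked paraformaldehyde), −78→−20 °C; NaHCO3 (aq)
Reagents that add atoms: formaldehyde, C=O
Why: Second half of the trichloroethylene route: n-BuLi deprotonates both hydroxyls, eliminates HCl and exchanges the remaining chlorine to give the lithium alkoxyacetylide, which adds to formaldehyde (C15); the substrate holds no carbonyl group at this point, which is the reason for the masked lactone and the late ketone and ester.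

Step 11
Reactants: 19 cis-cyclooctene triol with C10 alkynyl ether
Product: 20 C15 tert-butyldiphenylsilyl ether of 19 (C1 and C8 hydroxyls free)
Conditions: t-BuPh2SiCl, imidazole, CH2Cl2, 0 °C
Reagents that add atoms: tert-butyl(chloro)diphenylsilane, CC(C)(C)[Si](Cl)(c1ccccc1)c1ccccc1
Why: Selective silylation of the primary hydroxyl by a bulky silyl chloride under buffered, non-acidic conditions that the alkynyl ether tolerates.

Step 12
Reactants: 20 C15 silyl ether diol
Product: 21 cis-cyclooctenone: C1 ketone conjugated with C2=C5, C8–OH free, C10 alkynyl ether, O-methyl lactol; 6R,7R,8R,10R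
Conditions: MnO2 (excess), CH2Cl2, 23 °C
Reagents that add atoms: none
Why: Neutral heterogeneous allylic oxidation: MnO2 oxidises only the allylic C1 alcohol, which gives the enone and removes the C1 centre; the product may sit partly as its transannular C8–O hemiketal.

Step 13
Reactants: 21 cis-cyclooctenone with free C8 hydroxyl; 22 isobutyric anhydride
Product: 23 key-step precursor: cis-cyclooctenone C10 alkynyl ether with C8 isobutyrate, C15 tert-butyldiphenylsilyl ether and O-methyl lactol at C12; 6R,7R,8R,10R
Conditions: 22, DMAP, Et3N, CH2Cl2, 0→23 °C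
Reagents that add atoms: none
Why: DMAP-catalysed acylation of the C8 hydroxyl, drawn from the hemiketal equilibrium through the open hydroxy ketone, installs the isobutyrate under basic conditions that spare the alkynyl ether.

Step 14
Reactants: 23 cyclooctenone C10 alkynyl ether
Product: 25 furanone-bridged ten-membered ring: C1 ketone, C2=C3 in the furanone (O, C3, C2, C1, C10), (Z)-C4=C5 with C15 silyl ether, C8 isobutyrate, O-methyl lactol at C12; 6R,7R,8R,10R, via tricyclic alkoxycyclobutene 24 (not isolated)
Conditions: hν (365 nm), degassed CH2Cl2 (1 mM), −70 °C; then dark, −70→23 °C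
Reagents that add atoms: none
Why: Proposed new method: light absorbed by the cyclooctenone (n→π*, then the triplet) should join the enone α-carbon C2 to the oxygen-bearing alkyne carbon C3 across the three-atom tether C1–C10–O (5-exo-dig closure of the ring O–C3–C2–C1–C10), and the resulting C5/C4 1,4-biradical should collapse to the four-membered ring (radical recombination), giving alkoxycyclobutene 24 with its C3=C4 bond at the fusion carbon of the five- and four-membered rings. The closest known reactions are the intramolecular enone–alkyne [2+2] photocycloaddition with a three-atom tether, the Ficini-type [2+2] of enones with heteroatom-substituted alkynes (same pairing of the donor-bearing alkyne carbon with the enone α-carbon), and the thermal two-carbon ring expansion of cis-fused cyclobutenes. The strain of that fusion-carbon alkene and the gain of vinylogous-ester and diene conjugation should allow conrotatory 4π opening of the C2–C5 bond at or below room temperature, so the ten-membered ring arises by expansion of the eight-membered one and not by an end-to-end cyclisation. The product has no new stereocentre: C2 and C5 are stereogenic only in 24, where the C5–C9 bridge fixes C2 and cis 4/8 fusion is expected at C5, and C6, C7, C8 and C10 are not touched. The step needs 1,5-regiochemistry (set by the tether and matched by the polarity of the alkynyl ether), cis fusion, and one sense of rotation, which the furanone ring enforces because C1 is held cis to the oxygen on C3 and must turn outward, so that C6 turns inward and C4=C5 forms with C6 cis to C3 while C2=C3 is trans in the ten-membered ring. Irradiating at −70 °C at a wavelength that 24 does not absorb, then warming in the dark, keeps light from the furanone and keeps the tertiary alkynyl ether below the temperature of its retro-ene loss of ketene.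

Step 15
Reactants: 25 furanone-bridged ten-membered ring with O-methyl lactol
Product: 26 lactol: as 25 with C12–OH in place of C12–OCH3
Conditions: AcOH/THF/H2O (3:1:1), 35 °C
Reagents that add atoms: water, O
Why: Mild aqueous acid hydrolysis of the 2-methoxytetrahydrofuran (a 2-deoxyfuranoside-type acetal) should free the lactol without loss of the silyl ether or the ester; the acid-sensitive alkynyl ether is no longer present.

Step 16
Reactants: 26 lactol
Product: 27 γ-lactone (C12 carbonyl, C11 methylene unsubstituted): the key-step product in its lactone form, C15 tert-butyldiphenylsilyl ether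
Conditions: PhI(OAc)2, TEMPO (cat.), CH2Cl2, 23 °C
Reagents that add atoms: none
Why: Oxoammonium (TEMPO) oxidation of a lactol to the lactone; no other free hydroxyl is present.

Step 17
Reactants: 27 γ-lactone
Product: 29 C11 (dimethylamino)methyl lactone (Mannich base), via lithium enolate 28 (not isolated)
Conditions: LiN(SiMe3)2 (1.05 equiv), THF, −78 °C; Me2N=CH2 I, −78→0 °C
Reagents that add atoms: N,N-dimethylmethyleneiminium iodide, C=[N+](C)C.[I-]
Why: Kinetic deprotonation of the lactone α-methylene (more acidic and less hindered than the isobutyrate α-CH; the furanone has no enolisable hydrogen) and Mannich reaction of the lithium enolate with the iminium salt.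

Step 18
Reactants: 29 Mannich base
Product: 31 α-methylene lactone (C11=C13), C15 tert-butyldiphenylsilyl ether, via trimethylammonium iodide 30 (not isolated)
Conditions: MeI, CH2Cl2/MeOH, 23 °C; then NaHCO3 (aq), EtOAc, 23 °C
Reagents that add atoms: none
Why: N-Methylation and base-induced β-elimination of trimethylamine from the β-ammonio lactone (Hofmann-type elimination) give the exocyclic methylene.

Step 19
Reactants: 31 α-methylene lactone silyl ether
Product: 32 target CNP0176924.3
Conditions: HF·pyridine, pyridine, THF, 0→23 °C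
Reagents that add atoms: none
Why: Fluoride cleavage of the primary silyl ether under buffered, weakly acidic conditions, which the α-methylene lactone and the furanone tolerate better than basic fluoride.

**Compound list**

1 | (R)-citramalic acid, (2R)-2-hydroxy-2-methylbutanedioic acid | OC(=O)[C@@](C)(CC(=O)O)O | starting material
2 | (R)-2-(2,2,4-trimethyl-5-oxo-1,3-dioxolan-4-yl)acetic acid | O=C1OC(C)(C)O[C@]1(C)CC(=O)O | intermediate
3 | [2-(1,3-dioxolan-2-yl)ethyl]magnesium bromide | Br[Mg]CCC1OCCO1 | starting material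
4 | (R)-2-(2,2,4-trimethyl-5-oxo-1,3-dioxolan-4-yl)acetyl chloride | O=C1OC(C)(C)O[C@]1(C)CC(=O)Cl | intermediate
5 | (R)-5-[4-(1,3-dioxolan-2-yl)-2-oxobutyl]-2,2,5-trimethyl-1,3-dioxolan-4-one (C8 ketone) | O=C1OC(C)(C)O[C@]1(C)CC(=O)CCC2OCCO2 | intermediate
6 | acrolein | C=CC=O | starting material
7 | (Z)-enol diisopinocampheylborinate of 5 (C7=C8, boron on the C8 oxygen) | O=C1OC(C)(C)O[C@]1(C)C/C(=C/CC2OCCO2)OB([C@@H]3C[C@@H]4C[C@H]([C@H]3C)C4(C)C)[C@@H]5C[C@@H]6C[C@H]([C@H]5C)C6(C)C | intermediate
8 | (R)-5-[(3S,4R)-3-(1,3-dioxolan-2-ylmethyl)-4-hydroxy-2-oxohex-5-en-1-yl]-2,2,5-trimethyl-1,3-dioxolan-4-one (6,7-syn aldol) | O=C1OC(C)(C)O[C@]1(C)CC(=O)[C@@H](CC2OCCO2)[C@H](O)C=C | intermediate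
9 | (R)-5-[(2R,3R,4R)-3-(1,3-dioxolan-2-ylmethyl)-2,4-dihydroxyhex-5-en-1-yl]-2,2,5-trimethyl-1,3-dioxolan-4-one (6,8-anti diol) | O=C1OC(C)(C)O[C@]1(C)C[C@@H](O)[C@@H](CC2OCCO2)[C@H](O)C=C | intermediate
10 | (3R,5R)-5-[(2S,3R)-1-(1,3-dioxolan-2-yl)-3-hydroxypent-4-en-2-yl]-3-hydroxy-3-methyldihydrofuran-2(3H)-one (C1/C8 lactone) | C[C@@]1(O)C[C@@H](OC1=O)[C@@H](CC2OCCO2)[C@H](O)C=C | intermediate
11 | (3R,5R)-3-hydroxy-5-[(2R,3R)-5-methoxy-2-vinyltetrahydrofuran-3-yl]-3-methyldihydrofuran-2(3H)-one (anomers at C12) | C[C@@]1(O)C[C@@H](OC1=O)[C@H]2CC(OC)O[C@@H]2C=C | intermediate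
12 | trichloroethylene | ClC=C(Cl)Cl | starting material
13 | (3R,5R)-3-[(E)-1,2-dichlorovinyloxy]-5-[(2R,3R)-5-methoxy-2-vinyltetrahydrofuran-3-yl]-3-methyldihydrofuran-2(3H)-one | C[C@@]1(O/C(Cl)=C\Cl)C[C@@H](OC1=O)[C@H]2CC(OC)O[C@@H]2C=C | intermediate
14 | (3R,5R)-3-[(E)-1,2-dichlorovinyloxy]-5-[(2R,3R)-5-methoxy-2-vinyltetrahydrofuran-3-yl]-3-methyltetrahydrofuran-2-ol (lactol) | C[C@@]1(O/C(Cl)=C\Cl)C[C@@H](OC1O)[C@H]2CC(OC)O[C@@H]2C=C | intermediate
15 | vinylmagnesium bromide | C=C[Mg]Br | starting material
16 | (1R,3R)-3-[(E)-1,2-dichlorovinyloxy]-1-[(2R,3R)-5-methoxy-2-vinyltetrahydrofuran-3-yl]-3-methylhex-5-ene-1,4-diol (C1 epimers) | C=CC(O)[C@](C)(O/C(Cl)=C\Cl)C[C@@H](O)[C@H]1CC(OC)O[C@@H]1C=C | intermediate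
17 | cis-cyclooctene diol: C1–OH, C2=C5, C8–OH, C10 methyl and (E)-1,2-dichlorovinyl ether, trans-fused 12-methoxytetrahydrofuran at C6–C7; 6R,7R,8R,10R | O[C@@H]1C[C@@](C)(O/C(Cl)=C\Cl)C(O)/C=C\[C@H]2OC(OC)C[C@H]12 | intermediate
18 | trilithio species: C1 and C8 lithium alkoxides, C10–O–C≡C–Li | [Li]O[C@@H]1C[C@@](C)(OC#C[Li])C(O[Li])/C=C\[C@H]2OC(OC)C[C@H]12 | intermediate
19 | cis-cyclooctene triol with C10–O–C≡C–CH2OH | O[C@@H]1C[C@@](C)(OC#CCO)C(O)/C=C\[C@H]2OC(OC)C[C@H]12 | intermediate
20 | C15 tert-butyldiphenylsilyl ether of 19 | O[C@@H]1C[C@@](C)(OC#CCO[Si](c3ccccc3)(c3ccccc3)C(C)(C)C)C(O)/C=C\[C@H]2OC(OC)C[C@H]12 | intermediate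
21 | cis-cyclooctenone (C1 ketone) with free C8–OH, C10 alkynyl ether | O[C@@H]1C[C@@](C)(OC#CCO[Si](c3ccccc3)(c3ccccc3)C(C)(C)C)C(=O)/C=C\[C@H]2OC(OC)C[C@H]12 | intermediate
22 | isobutyric anhydride | CC(C)C(=O)OC(=O)C(C)C | starting material
23 | key-step precursor: cyclooctenone C10 alkynyl ether, C8 isobutyrate, C15 silyl ether, O-methyl lactol at C12; 6R,7R,8R,10R | CC(C)C(=O)O[C@@H]1C[C@@](C)(OC#CCO[Si](c3ccccc3)(c3ccccc3)C(C)(C)C)C(=O)/C=C\[C@H]2OC(OC)C[C@H]12 | intermediate
24 | tricyclic alkoxycyclobutene: new bonds C2–C3 and C5–C4, C3=C4, cis 4/8 fusion | CC(C)C(=O)O[C@@H]1C[C@@]2(C)OC3=C(CO[Si](c4ccccc4)(c4ccccc4)C(C)(C)C)[C@H]([C@H]3C2=O)[C@H]5OC(OC)C[C@H]15 | intermediate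
25 | key-step product: furanone-bridged ten-membered ring, (Z)-C4=C5, C15 silyl ether, C8 isobutyrate, O-methyl lactol at C12 | C1C(OC)O[C@@H]2/C=C(/CO[Si](c4ccccc4)(c4ccccc4)C(C)(C)C)C3=CC(=O)[C@@](C)(C[C@@H](OC(=O)C(C)C)[C@@H]12)O3 | intermediate
26 | lactol (C12–OH) of 25 | C1C(O)O[C@@H]2/C=C(/CO[Si](c4ccccc4)(c4ccccc4)C(C)(C)C)C3=CC(=O)[C@@](C)(C[C@@H](OC(=O)C(C)C)[C@@H]12)O3 | intermediate
27 | γ-lactone without methylene, C15 silyl ether | C1C(=O)O[C@@H]2/C=C(/CO[Si](c4ccccc4)(c4ccccc4)C(C)(C)C)C3=CC(=O)[C@@](C)(C[C@@H](OC(=O)C(C)C)[C@@H]12)O3 | intermediate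
28 | lithium enolate of lactone 27 (C11=C12–OLi) | C1=C(O[Li])O[C@@H]2/C=C(/CO[Si](c4ccccc4)(c4ccccc4)C(C)(C)C)C3=CC(=O)[C@@](C)(C[C@@H](OC(=O)C(C)C)[C@@H]12)O3 | intermediate
29 | C11 (dimethylamino)methyl lactone | CN(C)CC1C(=O)O[C@@H]2/C=C(/CO[Si](c4ccccc4)(c4ccccc4)C(C)(C)C)C3=CC(=O)[C@@](C)(C[C@@H](OC(=O)C(C)C)[C@@H]12)O3 | intermediate
30 | C11 (trimethylammonio)methyl lactone iodide | C[N+](C)(C)CC1C(=O)O[C@@H]2/C=C(/CO[Si](c4ccccc4)(c4ccccc4)C(C)(C)C)C3=CC(=O)[C@@](C)(C[C@@H](OC(=O)C(C)C)[C@@H]12)O3.[I-] | intermediate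
31 | α-methylene lactone, C15 tert-butyldiphenylsilyl ether | C=C1C(=O)O[C@@H]2/C=C(/CO[Si](c4ccccc4)(c4ccccc4)C(C)(C)C)C3=CC(=O)[C@@](C)(C[C@@H](OC(=O)C(C)C)[C@@H]12)O3 | intermediate
32 | CNP0176924.3 (6R,7R,8R,10R) | C=C1C(=O)O[C@@H]2/C=C(/CO)C3=CC(=O)[C@@](C)(C[C@@H](OC(=O)C(C)C)[C@@H]12)O3 | target

**Step count and risk**

Total step count: 19. Longest linear sequence: 19 steps from (R)-citramalic acid (the route is fully linear).

Steps most likely to fail:

1. Step 14 (proposed new method). What may go wrong:
   - After excitation the cyclooctenone may relax to its trans isomer and add to the alkyne in the ground state with trans ring fusion, which would open to the wrong C4=C5 geometry.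
   - The C6 hydrogen may shift to the excited carbonyl (photoenolisation), with loss of the C6 centre or deconjugation.
   - The alkynyl ether may fragment to a ketene before it reacts.

   Fallback with known reactions only, setting out from hydroxy lactone 11. Addition of the lithium acetylide of 2-[(tert-butyldiphenylsilyloxy)methyl]but-1-en-3-yne (THF, −78 °C) to the lactone carbonyl would give the α′-hydroxy ynone F1. Et2NH in EtOH (conjugate addition, then 5-endo closure by the C10 hydroxyl) would give the 3(2H)-furanone F2. Isobutyric anhydride/DMAP would give the diene F3. Ring-closing metathesis of the C6 vinyl group with the 1,1-disubstituted C4 alkene (second-generation Hoveyda–Grubbs catalyst, toluene, 80 °C, 1 mM) would close the ten-membered ring at C4=C5 and come back to the route at 25; the C4=C5 geometry would have to be checked there.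

2. Step 10. What may go wrong: slow or incomplete chlorine–lithium exchange in the aggregated trilithio species, and loss of the tertiary alkynyl ether (retro-ene fragmentation, or addition of the neighbouring C1 hydroxyl across the triple bond) while the acetylide is warmed with formaldehyde or worked up.

   Fallback, setting out from dichlorovinyl ether 17. The same n-BuLi treatment is used, but the acetylide and both alkoxides are captured at −78 °C with methyl chloroformate to give the alkynoate bis(methyl carbonate) F4. This is reduced with i-Bu2AlH (CH2Cl2, −78 °C; ester to the propargylic alcohol, carbonates to the alcohols) and comes back at triol 19. C15 thus enters at the carboxyl level in a reaction that is complete in the cold.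

3. Step 9. What may go wrong: intermolecular metathesis (oligomers) outrunning the slow closure of the eight-membered ring at the hindered C1 vinyl carbinol, and ruthenium hydride isomerisation of the allylic alcohol to a ketone.

   Fallback, setting out from lactone 13. Oxidative cleavage of the vinyl group (K2OsO4·2H2O cat., NaIO4, 2,6-lutidine, dioxane/H2O; the dichloroalkene is too electron-poor to react) gives aldehyde F5. Stork–Zhao olefination (Ph3P=CHI, THF, −78 °C) gives the (Z)-vinyl iodide F6, and i-Bu2AlH (−78 °C) gives the lactol F7. Nozaki–Hiyama–Kishi cyclisation of its open hydroxy-aldehyde form (CrCl2, NiCl2 cat., DMSO, 23 °C) then forms the C1–C2 bond and comes back at cyclooctene diol 17.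

Further compounds
F1 | step 14 | α′-hydroxy ynone from 11: C10(OH)–C1(=O)–C≡C–C(=CH2)CH2OSi(t-Bu)Ph2, C8–OH free | C=C(CO[Si](c1ccccc1)(c1ccccc1)C(C)(C)C)C#CC(=O)[C@](C)(O)C[C@@H](O)[C@H]2CC(OC)O[C@@H]2C=C
F2 | step 14 | 3(2H)-furanone with 5-(alk-1-en-2-yl) group, C8–OH free | C=C(CO[Si](c1ccccc1)(c1ccccc1)C(C)(C)C)C3=CC(=O)[C@](C)(O3)C[C@@H](O)[C@H]2CC(OC)O[C@@H]2C=C
F3 | step 14 | C8 isobutyrate of F2 (diene for ring closure at C4=C5) | C=C(CO[Si](c1ccccc1)(c1ccccc1)C(C)(C)C)C3=CC(=O)[C@](C)(O3)C[C@@H](OC(=O)C(C)C)[C@H]2CC(OC)O[C@@H]2C=C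
F4 | step 10 | methyl 3-alkoxypropiolate at C10–O with C1 and C8 methyl carbonates | COC(=O)O[C@@H]1C[C@@](C)(OC#CC(=O)OC)C(OC(=O)OC)/C=C\[C@H]2OC(OC)C[C@H]12
F5 | step 9 | aldehyde from cleavage of the C6 vinyl group of 13 | C[C@@]1(O/C(Cl)=C\Cl)C[C@@H](OC1=O)[C@H]2CC(OC)O[C@@H]2C=O
F6 | step 9 | (Z)-2-iodovinyl lactone | C[C@@]1(O/C(Cl)=C\Cl)C[C@@H](OC1=O)[C@H]2CC(OC)O[C@@H]2/C=C\I
F7 | step 9 | (Z)-2-iodovinyl lactol | C[C@@]1(O/C(Cl)=C\Cl)C[C@@H](OC1O)[C@H]2CC(OC)O[C@@H]2/C=C\I
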